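The readings were computed from invented constants, and the scatter is random.

Ash holds 0.0125 M of incoming ligand from its first minute, while cedar, starting from none, averages 0.00767 M over its 15 h of dosing, less than ash, as long as you ignore what reacts.

| flask | starting complex | incoming ligand | leaving ligand | temperature | remark | time |
|---|---|---|---|---|---|---|
| red | 0.010 M | 0.013 M (fed, over 15 h) | 0.050 M | 35 °C | run made earlier; the fed solution adds 1.0 times the starting volume |  |
| grey | 0.010 M | 0.050 M (fed, over 15 h) | 0.050 M | 50 °C | run made earlier; the fed solution adds 1.0 times the starting volume |  |
| green | 0.010 M | 0.025 M (fed, over 15 h) | 0.025 M | 35 °C | run made earlier; the fed solution adds 1.0 times the starting volume |  |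
| cedar | 0.010 M | 0.0250 M (fed, over 15 h) | 0.0500 M | 50 °C | the fed solution adds 1.0 times the starting volume | 15 h |
| ash | 0.010 M | 0.0250 M | 0.0500 M | 50 °C | everything together at the start, the whole solution of incoming ligand included, so that from the start the volume is larger by 1.0 times the starting volume | 15 h |

- red (time / h: complex with one exchanged / %, starting complex / %): 5.00: 0, 96; 10.0: 5, 97; 15.0: 3, 91; 20.0: 10, 89; 25.0: 13, 84
- grey (time / h: complex with one exchanged / %, starting complex / %): 1.00: 0, 96; 2.00: 3, 96; 3.00: 9, 92; 6.00: 20, 78; 12.0: 47, 44
- green (time / h: complex with one exchanged / %, starting complex / %): 2.00: 0, 98; 4.00: 3, 100; 6.00: 2, 98; 12.0: 8, 93; 25.0: 22, 77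

(readings scatter by 1.5 percentage points)

* the winner by amount of complex with one exchanged, in percent of the starting complex charged; "neither" if no more than 2 percentage points parts them (cedar / ash / neither)
* how much complex with one exchanged is there at the end, in percent of the starting complex charged: cedar
* how much complex with one exchanged is there at the end, in percent of the starting complex charged: ash

- charges are per starting volume, the dose included; the dosed solution carries all of it
- a reading or a percentage of leaving ligand counts all its forms, free or not

Call that average c̄, the concentration of incoming ligand averaged over the run. The bench rule is pseudo-first-order: you count the ligand as unconsumed, and the fraction of starting complex left is exp(−D), with the exponent D, at one temperature, proportional to c̄ times time. Grey, at the same 50 °C, is your yardstick: 44% left at 12.0 h gives D = 0.821 on a c̄ of 0.0133 M. Scaled from grey, the rule leaves 55.2% in cedar and 38.0% in ash.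

The rule stops where the ligand used is no small share of its charge, and here the charge is 2.50 times the starting complex, so the loss the rule reckons for ash takes 24.8% of it. I therefore subtract the mean of the used ligand from each c̄: half its end value in ash, where the loss starts at once, and a third in grey and cedar, where it grows roughly with the square of time. That gives 0.0122 M for grey, 0.00693 M for cedar and 0.0110 M for ash, and so 55.9% and 39.9% of starting complex left in cedar and ash. Grey's balance at that reading also lacks 9.00%, which I read as a second exchange; dividing that gap by grey's complex with one exchanged and by D gives g = 0.233, and complex with one exchanged is then the loss divided by one plus gD. My reckoning gives 38.8% for cedar and 49.5% for ash.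

The forecast, for ash below my reckoning, names ash with 34% for cedar and 44% for ash: “Ash wins, because dosing wastes early time”.

The flasks give 38.6% of complex with one exchanged in cedar and 49.6% in ash, so ash wins, with 56.9% of starting complex left in cedar and 40.3% in ash.

starting complex + incoming ligand → leaving ligand + complex with one exchanged (k = 0.00160 M⁻¹ s⁻¹, Ea = 85.0 kJ mol⁻¹); complex with one exchanged + incoming ligand → leaving ligand + complex with two exchanged (k = 5.80 × 10⁻⁴ M⁻¹ s⁻¹, Ea = 83.0 kJ mol⁻¹); crystals ⇌ leaving ligand, rate k3*(cs3 - [leaving ligand]) while solid is left; crystals form when [leaving ligand] > cs3 (solubility = 2.20 mM, k = 3.60 × 10⁻⁴ s⁻¹); (constants at 50 °C) A neighbouring flask repeats cedar with 0.015 M of incoming ligand, which is 1.50 equiv. Its c̄ is cedar's 0.00767 M scaled by the charge, 0.00460 M; the rule leaves 70.0%, the used ligand brings c̄ to 0.00410 M, and the reckoning gives 70.9% of starting complex and 27.0% of complex with one exchanged. That flask ends at 71.4% of starting complex and 26.8% of complex with one exchanged.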